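Readings and results stem from a simulated flask for an exercise; scatter was added.

I decided to hold every reading against the statistical case: the coupling partner picks substrate, single product and bis adduct at equal rates, so additions per substrate count as a Poisson variable of mean e, the equivalents charged. The bis adduct share is then S = e·e/2·exp(−e).

| flask | substrate | coupling partner | remark | time |
|---|---|---|---|---|
| Wednesday's | 0.060 M | 0.50 equiv | run made earlier |  |
| Monday's | 0.060 M | 2 equiv | run made earlier |  |
| Saturday's | 0.12 M | 1 equiv | run made earlier |  |
| flask | 0.060 M | 1.00 equiv |  | 6.0 min |

- Wednesday's (time / min: bis adduct / %, triple product / %): 0.667: 4.7, 0.7; 2.00: 4.8, 0.7; 3.00: 4.7, 0; 5.00: 4.8, 0; 8.00: 4.1, 0.5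
- Monday's (time / min: bis adduct / %, triple product / %): 1.33: 11.7, 1.8; 3.00: 4.7, 2.0; 4.00: 4.8, 0.9; 6.00: 2.9, 0.2; 8.00: 0.7, 1.8
- Saturday's (time / min: bis adduct / %, triple product / %): 0.667: 13.4, 0; 2.00: 12.2, 0; 3.00: 11.8, 0; 5.00: 11.1, 0.6; 8.00: 11.0, 0

(each reading ± 1 percentage point)

- the analysis behind the earlier runs scatters by 1 percentage point, standard deviation
- steps thought possible: substrate + coupling partner -> single product + by-product; single product -> decomposed reagent; coupling partner + bis adduct -> triple product + by-product; triple product + by-product -> side product; coupling partner + single product -> bis adduct + by-product; coupling partner <-> dormant form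

- equivalents of coupling partner to substrate, everything else as given, that leave most bis adduct at 6.0 min
- the amount of bis adduct then, in percent of the substrate charged
- the amount of bis adduct with the amounts as given

Had Wednesday's run stopped? It read 4.7% at 0.667 min and 4.8% at 5.00 min, a ratio of 1.02, so I left time out of my reckoning.

How much of the zero arrived? Wednesday's 4.8% over its S of 7.58% gives 0.633. I call this the retention ρ, read bis adduct over S.

Did it travel? At e of 1, S is 18.4%, and Saturday's last 11.0% gives 0.598 at double the concentration. Monday's 2.9% gives 0.107, so I sought the best charge below 2 equiv. For the flask I committed to ρ·S = 11.6%.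

The forecast stood lower on the flask, at 10.5%, but gave 15% at 1.3 equiv: “The optimum is therefore just past the point of partner exhaustion”.

The flask gave 8.15%, and the best charge 1.12 equiv gave 8.34%.

    substrate + coupling partner → single product + by-product (k = 0.930 L mol⁻¹ s⁻¹)
    single product → decomposed reagent (k = 0.0360 s⁻¹)
    coupling partner + bis adduct → triple product + by-product (k = 1.20 L mol⁻¹ s⁻¹)
    triple product + by-product → side product (k = 3.00 L mol⁻¹ s⁻¹)
    coupling partner + single product → bis adduct + by-product (k = 0.940 L mol⁻¹ s⁻¹)
    coupling partner ⇌ dormant form (K = 0.230, k = 0.0470 s⁻¹)

The flask's own retention came to 0.443, so my 11.6% stood too high. With the loss of single product to decomposed reagent struck out, the flask gives 16.9%, a retention of 0.918.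

For a neighbouring flask charged with 0.400 equiv, everything else as in the flask, ρ·S gives 3.40%. The computed value is 2.96%, with the coupling partner, the limiting reagent, at 0% of its charge.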